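## Retrosynthetic overview
1. The ring ketone comes from a C5 carbinol, oxidised in the last step. Rings A (cyclopentane) and B (cyclohexene) close together in one intramolecular Diels–Alder reaction of a linear all-E tetraenoic acid (bonds C3–C7 and C2–C10). This sets C2, C3, C7 and C10.
2. The linear acid is cut at C4–C5 by a vinylogous Mukaiyama aldol between an α-methyl-β,γ-unsaturated aldehyde and the dienolate of cheap 2-ethylhex-2-enoic acid. C4 and C5 are set from C6.
3. Key disconnection, C5–O: the aldehyde comes from an achiral hydrocarbon tetraene by enantioselective oxo transfer and 1,2-H shift. This single C–O bond formation brings in the oxygen that ends as the ring ketone, creates C6, and is the only source of absolute configuration.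
4. The tetraene comes from methacrolein by three olefinations.

**Chain numbering used below.** C1 = CO2H, C2 = C(Et)(CO2H), C3 and C7 = ring-fusion CH, C4 = CHEt, C5 = C=O, C6 = CHMe, C8 = C(Me)=, C9 = =CH, C10 = C(Et)(styryl), C11=C12–Ph. The target is (2R,3R,4S,6S,7R,10S): a trans-fused bicycle in which H3, Et4, CO2H and styryl lie on one face, and H7, Me6, Et2 and Et10 on the other.

**Assumption.** The sense of induction of the new ruthenium catalyst must be found by experiment. Both antipodes of the ligand are accessible, and the one that gives (S)-12 is meant. por* is the dianion of the D4-symmetric 5,10,15,20-tetrakis(1,2,3,4,5,6,7,8-octahydro-1,4:5,8-dimethanoanthracen-9-yl)porphyrin.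

## Route

Step 1
Reactants: 1 methacrolein; 2 2-(triphenylphosphoranylidene)propanal
Product: 3 (2E)-2,4-dimethylpenta-2,4-dienal
Conditions: CH2Cl2, BHT (cat.), 40 °C, 24 h
Reagents that add atoms: none
Why: Wittig olefination with a stabilised formyl ylide is E-selective and stops after one homologation, because the α-branched dienal formed is less electrophilic than methacrolein.

Step 2
Reactants: 4 propyltriphenylphosphonium bromide; 5 ethyl formate
Product: 7 2-(triphenylphosphoranylidene)butanal, via propylidenetriphenylphosphorane 6 (not isolated)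
Conditions: KOtBu (2 equiv), THF, 0 °C; then HCO2Et, 0 °C to rt
Reagents that add atoms: none
Why: C-formylation of a non-stabilised phosphorane with a formate ester works because the second equivalent of base converts the acylphosphonium salt into the stabilised ylide.

Step 3
Reactants: 3 (2E)-2,4-dimethylpenta-2,4-dienal; 7 2-(triphenylphosphoranylidene)butanal
Product: 8 (2E,4E)-2-ethyl-4,6-dimethylhepta-2,4,6-trienal
Conditions: PhMe, 100 °C, 24 h
Reagents that add atoms: none
Why: Wittig olefination with the stabilised ylide places the formyl group trans to the chain and so fixes the E geometry of C9=C10.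

Step 4
Reactants: 8 (2E,4E)-2-ethyl-4,6-dimethylhepta-2,4,6-trienal; 9 diethyl benzylphosphonate
Product: 10 [(1E,3E,5E)-3-ethyl-5,7-dimethylocta-1,3,5,7-tetraen-1-yl]benzene
Conditions: KOtBu, THF, 0 °C to rt
Reagents that add atoms: none
Why: Horner–Wadsworth–Emmons olefination with a benzylic phosphonate gives the E-styryl double bond C11=C12 and does not touch the other alkenes.

Step 5
Reactants: 10 [(1E,3E,5E)-3-ethyl-5,7-dimethylocta-1,3,5,7-tetraen-1-yl]benzene
Product: 12 (2S,3E,5E,7E)-6-ethyl-2,4-dimethyl-8-phenylocta-3,5,7-trienal, via vinyl epoxide 11 (not isolated)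
Conditions: Ru(por*)Cl2 (1 mol %), 2,6-dichloropyridine N-oxide (1.0 equiv), 4 Å MS, C6H6, 10 °C, dark; crude product used at once
Reagents that add atoms: 2,6-dichloropyridine N-oxide, [O-][n+]1c(Cl)cccc1Cl
Why: Proposed new method: enantioselective anti-Markovnikov oxo transfer with 1,2-hydride shift; the walled oxoruthenium porphyrin can reach only the unhindered terminal CH2 (C5, largest HOMO coefficient) of the polyene, since the trans-disubstituted and trisubstituted internal alkenes cannot approach side-on, which gives 2-alkenyl-2-methyloxirane 11; this stays bound to the Lewis-acidic tetravalent ruthenium centre in the chiral pocket, opens at the tertiary, trienyl-stabilised C6–O bond and collapses by migration of H from C5 to C6 anti to the leaving oxygen, so the C5–O bond made here sets C6 as S, while the neutral medium avoids enolisation or conjugation of the β,γ-unsaturated aldehyde; the closest known reaction types are the non-asymmetric metalloporphyrin-catalysed tandem epoxidation–isomerisation of styrenes and terminal 1,3-dienes to aldehydes and the asymmetric porphyrin epoxidation of styrenes, which have not been merged nor applied to a 1,1-disubstituted polyene terminus.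

Step 6
Reactants: 13 (2E)-2-ethylhex-2-enoic acid; 14 1,3-oxazolidin-2-one
Product: 16 3-[(2E)-2-ethylhex-2-enoyl]-1,3-oxazolidin-2-one, via mixed pivalic anhydride 15 (not isolated)
Conditions: PivCl, Et3N, THF, −20 °C; then LiCl, 14, rt
Reagents that add atoms: none
Why: Mixed-anhydride N-acylation of an oxazolidinone succeeds because attack occurs at the less hindered enoyl carbonyl and the E alkene is untouched.

Step 7
Reactants: 16 3-[(2E)-2-ethylhex-2-enoyl]-1,3-oxazolidin-2-one
Product: 17 3-[(1E,3E)-1-(tert-butyldimethylsilyloxy)-2-ethylhexa-1,3-dien-1-yl]-1,3-oxazolidin-2-one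
Conditions: NaN(SiMe3)2, THF, −78 °C; TBSCl, −78 °C to 0 °C
Reagents that add atoms: tert-butyldimethylsilyl chloride, CC(C)(C)[Si](C)(C)Cl
Why: γ-Deprotonation of the enimide and O-silylation give the (E,E)-vinylketene silyl N,O-acetal, as is usual for α-alkyl enimides.

Step 8
Reactants: 12 (2S,3E,5E,7E)-6-ethyl-2,4-dimethyl-8-phenylocta-3,5,7-trienal; 17 3-[(1E,3E)-1-(tert-butyldimethylsilyloxy)-2-ethylhexa-1,3-dien-1-yl]-1,3-oxazolidin-2-one
Product: 18 3-[(2E,4S,5R,6S,7E,9E,11E)-2,4,10-triethyl-5-hydroxy-6,8-dimethyl-12-phenyldodeca-2,7,9,11-tetraenoyl]-1,3-oxazolidin-2-one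
Conditions: TiCl4 (1.0 equiv), CH2Cl2, −78 °C; aq. NaHCO3 quench at −78 °C
Reagents that add atoms: none
Why: In this Kobayashi-type vinylogous Mukaiyama aldol the open transition state of the (E,E)-N,O-acetal gives γ-attack, the E-enimide and the 4,5-anti relation, while Felkin–Anh attack on (S)-12 (alkenyl as the large group) gives 5,6-syn, so C4 is S and C5 is R by relay from C6.

Step 9
Reactants: 18 3-[(2E,4S,5R,6S,7E,9E,11E)-2,4,10-triethyl-5-hydroxy-6,8-dimethyl-12-phenyldodeca-2,7,9,11-tetraenoyl]-1,3-oxazolidin-2-one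
Product: 20 (2E,4S,5R,6S,7E,9E,11E)-2,4,10-triethyl-5-hydroxy-6,8-dimethyl-12-phenyldodeca-2,7,9,11-tetraenoic acid, via peroxy acid 19 (not isolated)
Conditions: LiOH, H2O2, THF/H2O, 0 °C; Na2SO3, 0 °C; cold dilute HCl to pH 4
Reagents that add atoms: hydrogen peroxide, OO
Why: Hydroperoxide cleavage of an N-acyl oxazolidinone attacks the exocyclic carbonyl, and it is done here while the acyl carbon is still unhindered; sulfite reduces the percarboxylate before acidification, and the E geometry prevents lactonisation.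

Step 10
Reactants: 20 (2E,4S,5R,6S,7E,9E,11E)-2,4,10-triethyl-5-hydroxy-6,8-dimethyl-12-phenyldodeca-2,7,9,11-tetraenoic acid
Product: 21 (1S,2R,3S,3aR,4R,5S,7aR)-3,4,5-triethyl-2-hydroxy-1,7-dimethyl-5-[(E)-2-phenylethenyl]-2,3,3a,4,5,7a-hexahydro-1H-indene-4-carboxylic acid
Conditions: PhMe (0.01 M), BHT (5 mol %), 110 °C, 24 h
Reagents that add atoms: none
Why: In this thermal intramolecular Diels–Alder reaction through the carboxyl-endo transition state, the E alkenes fix both quaternary centres, and C4 and C6 each hold their H in the plane of the neighbouring trisubstituted alkene (A(1,3) strain), two reinforcing biases that select one face pair and give the trans-fused bicycle with C2 R, C3 R, C7 R and C10 S.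

Step 11
Reactants: 21 (1S,2R,3S,3aR,4R,5S,7aR)-3,4,5-triethyl-2-hydroxy-1,7-dimethyl-5-[(E)-2-phenylethenyl]-2,3,3a,4,5,7a-hexahydro-1H-indene-4-carboxylic acid
Product: 22 (1S,3S,3aR,4R,5S,7aR)-3,4,5-triethyl-1,7-dimethyl-2-oxo-5-[(E)-2-phenylethenyl]-2,3,3a,4,5,7a-hexahydro-1H-indene-4-carboxylic acid
Conditions: Dess–Martin periodinane, CH2Cl2, 0 °C to rt
Reagents that add atoms: none
Why: Dess–Martin oxidation is neutral and spares the alkenes and the acid, and Et at C4 and Me at C6 are already pseudo-equatorial, so the α-centres have no drive to epimerise.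

## Compound list
1 | methacrolein | C=C(C)C=O | starting material
2 | 2-(triphenylphosphoranylidene)propanal | CC(C=O)=P(c1ccccc1)(c1ccccc1)c1ccccc1 | starting material
3 | (2E)-2,4-dimethylpenta-2,4-dienal | C=C(C)/C=C(C)/C=O | intermediate
4 | propyltriphenylphosphonium bromide | CCC[P+](c1ccccc1)(c1ccccc1)c1ccccc1.[Br-] | starting material
5 | ethyl formate | CCOC=O | starting material
6 | propylidenetriphenylphosphorane | CCC=P(c1ccccc1)(c1ccccc1)c1ccccc1 | intermediate
7 | 2-(triphenylphosphoranylidene)butanal | CCC(C=O)=P(c1ccccc1)(c1ccccc1)c1ccccc1 | intermediate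
8 | (2E,4E)-2-ethyl-4,6-dimethylhepta-2,4,6-trienal | C=C(C)/C=C(C)/C=C(CC)/C=O | intermediate
9 | diethyl benzylphosphonate | CCOP(=O)(Cc1ccccc1)OCC | starting material
10 | [(1E,3E,5E)-3-ethyl-5,7-dimethylocta-1,3,5,7-tetraen-1-yl]benzene | C=C(C)/C=C(C)/C=C(CC)/C=C/c1ccccc1 | intermediate
11 | (2S)-2-[(1E,3E,5E)-4-ethyl-2-methyl-6-phenylhexa-1,3,5-trien-1-yl]-2-methyloxirane | C[C@@]1(CO1)/C=C(C)/C=C(CC)/C=C/c2ccccc2 | intermediate
12 | (2S,3E,5E,7E)-6-ethyl-2,4-dimethyl-8-phenylocta-3,5,7-trienal | O=C[C@@H](C)/C=C(C)/C=C(CC)/C=C/c1ccccc1 | intermediate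
13 | (2E)-2-ethylhex-2-enoic acid | CCC/C=C(CC)/C(=O)O | starting material
14 | 1,3-oxazolidin-2-one | O=C1NCCO1 | starting material
15 | (2E)-2-ethylhex-2-enoic pivalic anhydride | CCC/C=C(CC)/C(=O)OC(=O)C(C)(C)C | intermediate
16 | 3-[(2E)-2-ethylhex-2-enoyl]-1,3-oxazolidin-2-one | CCC/C=C(CC)/C(=O)N1CCOC1=O | intermediate
17 | 3-[(1E,3E)-1-(tert-butyldimethylsilyloxy)-2-ethylhexa-1,3-dien-1-yl]-1,3-oxazolidin-2-one | CC/C=C/C(CC)=C(/O[Si](C)(C)C(C)(C)C)N1CCOC1=O | intermediate
18 | 3-[(2E,4S,5R,6S,7E,9E,11E)-2,4,10-triethyl-5-hydroxy-6,8-dimethyl-12-phenyldodeca-2,7,9,11-tetraenoyl]-1,3-oxazolidin-2-one | O=C1OCCN1C(=O)/C(CC)=C/[C@H](CC)[C@H](O)[C@@H](C)/C=C(C)/C=C(CC)/C=C/c2ccccc2 | intermediate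
19 | (2E,4S,5R,6S,7E,9E,11E)-2,4,10-triethyl-5-hydroxy-6,8-dimethyl-12-phenyldodeca-2,7,9,11-tetraeneperoxoic acid | OOC(=O)/C(CC)=C/[C@H](CC)[C@H](O)[C@@H](C)/C=C(C)/C=C(CC)/C=C/c1ccccc1 | intermediate
20 | (2E,4S,5R,6S,7E,9E,11E)-2,4,10-triethyl-5-hydroxy-6,8-dimethyl-12-phenyldodeca-2,7,9,11-tetraenoic acid | OC(=O)/C(CC)=C/[C@H](CC)[C@H](O)[C@@H](C)/C=C(C)/C=C(CC)/C=C/c1ccccc1 | intermediate
21 | (1S,2R,3S,3aR,4R,5S,7aR)-3,4,5-triethyl-2-hydroxy-1,7-dimethyl-5-[(E)-2-phenylethenyl]-2,3,3a,4,5,7a-hexahydro-1H-indene-4-carboxylic acid | CC[C@@H]1[C@H](O)[C@@H](C)[C@@H]2C(C)=C[C@@](/C=C/c3ccccc3)(CC)[C@](CC)(C(=O)O)[C@H]21 | intermediate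
22 | (1S,3S,3aR,4R,5S,7aR)-3,4,5-triethyl-1,7-dimethyl-2-oxo-5-[(E)-2-phenylethenyl]-2,3,3a,4,5,7a-hexahydro-1H-indene-4-carboxylic acid | CC[C@@H]1C(=O)[C@@H](C)[C@@H]2C(C)=C[C@@](/C=C/c3ccccc3)(CC)[C@](CC)(C(=O)O)[C@H]21 | target

## Step count
- Total steps: 11.
- Longest linear sequence: 8 (steps 1, 3, 4, 5, 8, 9, 10, 11).

## Steps most likely to fail

**Step 5 (the proposed new oxidation).**
- Risks: low ee, because the trienyl-stabilised cation may lose the facial information; oxidation of an internal alkene; drift of 12 into conjugation.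
- The fallback sets out from 10 and comes back at 12, using known chemistry.
- Enantioselective 1,2-protoboration of a 2-substituted 1,3-diene under monovalent copper catalysis (CuCl, chiral bisphosphine, NaOtBu, B2pin2, MeOH, THF) puts boron on the terminal CH2 and a proton on C6. This gives the (R)-homoallylic pinacol boronate F1.
- NaBO3·4H2O in THF/H2O converts it into the (S)-primary alcohol F2.
- Dess–Martin oxidation buffered with NaHCO3 then returns 12.

**Step 8 (vinylogous aldol under substrate control alone).**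
- Risks: Felkin and anti selectivity may be only moderate, and 12 may epimerise on TiCl4.
- The fallback sets out from 13 (and uses 12) and comes back at 20. It moves from substrate control to auxiliary control.
- Compound 13 is coupled with (S)-4-isopropyloxazolidin-2-one (PivCl, Et3N, LiCl) to give the valine-derived enimide F3.
- NaN(SiMe3)2 and TBSCl give the chiral vinylketene silyl N,O-acetal F4.
- Its TiCl4-mediated reaction with 12 gives the anti adduct F5. The isopropyl group that overhangs the diene face is expected to reinforce the Felkin preference.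
- LiOH/H2O2 then gives 20.

**Step 10 (cycloaddition that makes two adjacent quaternary carbons with only a carboxylic acid as activator).**
- Risks: a slow reaction, decay of the polyene, and some reaction through the exo transition state.
- The fallback sets out from 18 and comes back at 21. It changes the dienophile to an enal.
- NaBH4 in THF/H2O removes the oxazolidinone to give the allylic 1,5-diol F6.
- MnO2 in CH2Cl2 oxidises only the allylic alcohol, giving the hydroxy enal F7.
- F7 has a lower LUMO and should cyclise at rt to 40 °C under the same A(1,3) control, giving the bicyclic hydroxy aldehyde F8.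
- Pinnick oxidation (NaClO2, NaH2PO4, 2-methylbut-2-ene, tBuOH/H2O) gives 21.

## Further compounds
F1 | step 5 | 2-[(2R,3E,5E,7E)-6-ethyl-2,4-dimethyl-8-phenylocta-3,5,7-trien-1-yl]-4,4,5,5-tetramethyl-1,3,2-dioxaborolane | CC1(C)OB(C[C@@H](C)/C=C(C)/C=C(CC)/C=C/c2ccccc2)OC1(C)C
F2 | step 5 | (2S,3E,5E,7E)-6-ethyl-2,4-dimethyl-8-phenylocta-3,5,7-trien-1-ol | OC[C@@H](C)/C=C(C)/C=C(CC)/C=C/c1ccccc1
F3 | step 8 | (4S)-3-[(2E)-2-ethylhex-2-enoyl]-4-isopropyl-1,3-oxazolidin-2-one | CCC/C=C(CC)/C(=O)N1[C@@H](C(C)C)COC1=O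
F4 | step 8 | (4S)-3-[(1E,3E)-1-(tert-butyldimethylsilyloxy)-2-ethylhexa-1,3-dien-1-yl]-4-isopropyl-1,3-oxazolidin-2-one | CC/C=C/C(CC)=C(/O[Si](C)(C)C(C)(C)C)N1[C@@H](C(C)C)COC1=O
F5 | step 8 | (4S)-3-[(2E,4S,5R,6S,7E,9E,11E)-2,4,10-triethyl-5-hydroxy-6,8-dimethyl-12-phenyldodeca-2,7,9,11-tetraenoyl]-4-isopropyl-1,3-oxazolidin-2-one | O=C1OC[C@H](C(C)C)N1C(=O)/C(CC)=C/[C@H](CC)[C@H](O)[C@@H](C)/C=C(C)/C=C(CC)/C=C/c2ccccc2
F6 | step 10 | (2E,4S,5R,6S,7E,9E,11E)-2,4,10-triethyl-6,8-dimethyl-12-phenyldodeca-2,7,9,11-tetraene-1,5-diol | OC/C(CC)=C/[C@H](CC)[C@H](O)[C@@H](C)/C=C(C)/C=C(CC)/C=C/c1ccccc1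
F7 | step 10 | (2E,4S,5R,6S,7E,9E,11E)-2,4,10-triethyl-5-hydroxy-6,8-dimethyl-12-phenyldodeca-2,7,9,11-tetraenal | O=C/C(CC)=C/[C@H](CC)[C@H](O)[C@@H](C)/C=C(C)/C=C(CC)/C=C/c1ccccc1
F8 | step 10 | (1S,2R,3S,3aR,4R,5S,7aR)-3,4,5-triethyl-2-hydroxy-1,7-dimethyl-5-[(E)-2-phenylethenyl]-2,3,3a,4,5,7a-hexahydro-1H-indene-4-carbaldehyde | CC[C@@H]1[C@H](O)[C@@H](C)[C@@H]2C(C)=C[C@@](/C=C/c3ccccc3)(CC)[C@](CC)(C=O)[C@H]21
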